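**Retrosynthetic overview**
1. No ring is formed: the furan ring is bought intact as furan 1 and the C16 chain as 1-bromohexadecane 2 (no 1,4-diketone/Paal–Knorr ring synthesis).
2. C2–alkyl bond (normal polarity): 2-furyllithium 3 + 2 ⇒ 2-hexadecylfuran 4.
3. Key bond, C5–CH2: the nucleophilic C5–H of 4 is joined to the acetate α-carbon, which is delivered by ethyl bromoacetate 5 as an electrophilic α-ester radical (an enolonium-type carbon) instead of the usual nucleophilic enolate.
4. The resulting ester 6 is not isolated; hydroxide in the same flask gives the target acid 7.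

Assumption: the target SMILES has no stereocentre and no stereogenic double bond, so "single enantiomer" means this one achiral constitution and no stereocontrol is needed.
Abbreviation: ppy = 2-phenylpyridinato (C11H8N), so fac-Ir(ppy)3 is Ir(C11H8N)3.

**Route**

Step 1
Reactants: 1 furan (1.5 equiv); 2 1-bromohexadecane (1.0 equiv)
Product: 4 2-hexadecylfuran, via 2-furyllithium 3 (not isolated)
Conditions: n-BuLi (1.2 equiv), THF, −78 → 0 °C, 1 h; then 2, 0 °C → rt, 16 h
Reagents that add atoms: n-butyllithium, [Li]CCCC (supplies only the lithium of intermediate 3; none of its atoms remain in 4)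
Why: Directed lithiation–alkylation of a heteroarene: n-BuLi removes the most acidic C–H of furan (C2, next to oxygen) and the resulting 2-furyllithium displaces bromide from the unhindered primary bromide by SN2; no stereocentre is formed.

Step 2
Reactants: 4 2-hexadecylfuran (1.0 equiv); 5 ethyl bromoacetate (2.0 equiv)
Product: 7 2-(5-hexadecylfuran-2-yl)acetic acid, via ethyl 2-(5-hexadecylfuran-2-yl)acetate 6 (not isolated)
Conditions: fac-Ir(ppy)3 (1 mol %), 2,6-lutidine (2.0 equiv), degassed MeCN/CH2Cl2 (1:1), blue LEDs (450 nm), rt, 16 h; then THF, 2 M aq LiOH (6 equiv), rt, 3 h; then 1 M HCl to pH 3–4, 0 °C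
Reagents that add atoms: lithium hydroxide, [Li+].[OH-] (its oxygen becomes the carboxyl OH oxygen of 7)
Why: Visible-light photoredox homolytic aromatic substitution followed by in-flask saponification: the excited trivalent iridium complex reduces 5 to bromide and the electrophilic radical ·CH2CO2Et, which adds to the only free α-position (C5) of the electron-rich furan, the adduct radical is oxidised by the tetravalent iridium complex and deprotonated by 2,6-lutidine to give ester 6, and LiOH then cleaves the ester by acyl–oxygen cleavage to acid 7; no stereocentre is formed.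

**Compound list**
1 | furan | c1ccoc1 | starting material
2 | 1-bromohexadecane | CCCCCCCCCCCCCCCCBr | starting material
3 | 2-furyllithium | [Li]c1ccco1 | intermediate (not isolated)
4 | 2-hexadecylfuran | CCCCCCCCCCCCCCCCc1ccco1 | intermediate
5 | ethyl bromoacetate | CCOC(=O)CBr | starting material
6 | ethyl 2-(5-hexadecylfuran-2-yl)acetate | CCCCCCCCCCCCCCCCc1ccc(CC(=O)OCC)o1 | intermediate (not isolated)
7 | 2-(5-hexadecylfuran-2-yl)acetic acid | CCCCCCCCCCCCCCCCc1ccc(CC(=O)O)o1 | target

**Totals**
Total step count: 2. Longest linear sequence: 2 steps (1 → 4 → 7).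

**Steps most likely to fail**
The route has only two steps, so step 2 is entered twice, once for each of its two stages.

First, step 2, the C–C bond-forming stage. The risks are incomplete conversion, attack at C3/C4, a second alkylation of 6, or hydrogen abstraction at its doubly activated CH2. The fallback sets out from 4 and comes back at 7. Compound 4 is heated with diethyl malonate and Mn(OAc)3·2H2O (2.2 equiv) and NaOAc in AcOH at 60–70 °C. Trivalent manganese oxidises the malonate to the more electrophilic malonyl radical, which substitutes C5 and gives diethyl 2-(5-hexadecylfuran-2-yl)malonate F1. KOH in aqueous EtOH followed by cold dilute HCl gives 2-(5-hexadecylfuran-2-yl)malonic acid F2, which loses one CO2 on warming in toluene at 80–90 °C to give 7. This replaces the photoredox cycle with a stoichiometric one-electron oxidant and a malonate that is decarboxylated afterwards.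

Second, step 1. The risks are sluggish SN2 of 3 on the long-chain bromide, E2 elimination to 1-hexadecene, and some 2,5-dialkylation. The fallback sets out from 1 and comes back at 4. Friedel–Crafts acylation of 1 with hexadecanoyl chloride (SnCl4, CH2Cl2, −20 → 0 °C) gives 1-(furan-2-yl)hexadecan-1-one F3. Wolff–Kishner reduction (Huang–Minlon: N2H4·H2O, KOH, diethylene glycol, 130 → 200 °C) through 1-(furan-2-yl)hexadecan-1-one hydrazone F4 then gives 4.

Third, step 2, the saponification stage. The furylacetic acid 7 is sensitive to acid and heat (decarboxylation, ring opening), and its lithium soap emulsifies on work-up. The fallback sets out from 4 and comes back at 7. The photoredox alkylation is run under strictly anhydrous conditions with trimethylsilyl bromoacetate (C[Si](C)(C)OC(=O)CBr) in place of 5, giving trimethylsilyl 2-(5-hexadecylfuran-2-yl)acetate F5. This silyl ester is cleaved to 7 simply by stirring with pH 7 phosphate buffer/THF at rt, with no hydroxide and no mineral acid.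

Further compounds
F1 | step 2 | diethyl 2-(5-hexadecylfuran-2-yl)malonate | CCCCCCCCCCCCCCCCc1ccc(C(C(=O)OCC)C(=O)OCC)o1
F2 | step 2 | 2-(5-hexadecylfuran-2-yl)malonic acid | CCCCCCCCCCCCCCCCc1ccc(C(C(=O)O)C(=O)O)o1
F3 | step 1 | 1-(furan-2-yl)hexadecan-1-one | CCCCCCCCCCCCCCCC(=O)c1ccco1
F4 | step 1 | 1-(furan-2-yl)hexadecan-1-one hydrazone | CCCCCCCCCCCCCCCC(=NN)c1ccco1
F5 | step 2 | trimethylsilyl 2-(5-hexadecylfuran-2-yl)acetate | CCCCCCCCCCCCCCCCc1ccc(CC(=O)O[Si](C)(C)C)o1
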